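67.6% is dawn's G ceiling: the G charged divided by the J and X charged together, a cap on product if each product uses one G. Dawn charges less G than J and X together, so there G is the limiting reagent.

the same everywhere: J 0.37 M; X 0.37 M; Z 37 mM
- green: G 0.64 M; run made earlier
- violet: G 0.69 M; run made earlier
- amber: G 0.91 M; run made earlier
- summer: G 0.814 M; time 12 h
- dawn: G 0.500 M; time 12 h

| run | time / h | L / % | Q / % |
|---|---|---|---|
| green | 1.00 | 22.4 | 4.2 |
| green | 3.00 | 38.1 | 7.7 |
| green | 5.00 | 46.6 | 8.1 |
| green | 8.00 | 53.6 | 13.7 |
| violet | 1.00 | 23.1 | 3.2 |
| violet | 3.00 | 41.5 | 8.2 |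
| violet | 5.00 | 48.1 | 11.6 |
| violet | 8.00 | 55.2 | 12.9 |
| amber | 0.667 | 21.3 | 3.1 |
| amber | 1.50 | 34.4 | 8.2 |
| amber | 4.00 | 52.2 | 12.2 |
| amber | 8.00 | 62.0 | 17.6 |

(standard deviation of a reading: 1 percentage point)

- G is single-handed; J and X are mirror images of each other, charged as a racemate, each of them at the stated concentration
- an excess is the difference of the two amounts in percent of their sum
- an excess is below zero if the other one leads
- the handed part of G does not stay in what it makes, so the products of the two hands are mirror images too

- the winner by excess of L over Q in the product; "neither" if no more than 2 percentage points parts them (summer / dawn / neither)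
- excess of L over Q in the product at the end, summer
- excess of L over Q in the product at the end, dawn

Why should a cap matter to the excess? Look at the excess in a run as product grows. Violet reads 75.7% at its first reading, and 62.1% at its last, with 68.1% turned over.

And summer? Its ceiling is 110%, above the whole charge, so I read it off amber's last reading, 55.8%.

So dawn gets violet's figure? That is my first round only. Put it back in: violet stood at that point with 0.186 M of G left, and dawn charges 0.190 M less, so I expect dawn to crawl as it nears its ceiling. I expect it to stop earlier on the falling line, which makes 62.1% my low estimate for dawn, not a value.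

Is the gap enough? My low estimate stands 6.3 percentage points above the amber reading I took for summer, more than the margin of 2 points, so I say dawn.

The forecast says dawn, with 56% for summer and 65% for dawn, on the grounds that “G is consumed one-for-one, so it caps conversion”. Its dawn figure lies above my low estimate.

The flask gives dawn: 56.7% for summer and 65.6% for dawn.

    G + J → L (k = 2.90 × 10⁻⁴ M⁻¹ s⁻¹)
    G + X → Q (k = 4.10 × 10⁻⁵ M⁻¹ s⁻¹)
    J + Z ⇌ X + Z, rate k3*[Z]*[J] forward; the back reaction follows from the equilibrium constant (k = 0.00150 M⁻¹ s⁻¹)
    2 Z ⇌ E, settled at all times (K = 12.0 M⁻¹)

Dawn holds L and Q together at 61.4% after 12.0 h, under its ceiling of 67.6%. Left for 120 h, it has 0% of its G and 67.6% of L and Q, so it does reach the ceiling, at an excess of 66.2%. A neighbour of summer charged with 0.20 M of G has a ceiling of 27.0%. After 12.0 h it has 1.89% of its G left and 26.5% of L and Q, at an excess of 72.1%.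

All runs were generated by integration with made-up constants; scatter was added.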